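**Assumption:** the target has no stereocentres (it is achiral), so "single enantiomer" is taken to mean the one constitution drawn; no stereocontrol is needed.

**Retrosynthetic overview**
1. The target is a linear C–O trimer of one monomer, 4-methoxy-2-isopropyl-5-methylphenol (5), with the last ring at the quinone level. Both diaryl ether bonds come from phenoxide addition–elimination on 2-bromo-6-isopropyl-3-methyl-1,4-benzoquinone (7), which is used twice.
2. The middle ring: the first aryloxyquinone 8 is hydrogenated and O-methylated at the unhindered OH to give phenol 10, the nucleophile for the second coupling.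
3. Bromoquinone 7 is made from 5 by ortho-bromination and oxidative demethylation.
4. Key C–C bond: the ring–CH3 bond of 5. A methyl nucleophile adds to p-quinone monoketal 3, the polarity-reversed (aryl-cation / enolonium-type) form of an electron-rich 4-methoxyphenol. Two natively nucleophilic carbons are joined, and the OH/OMe pattern is fixed in the same operation.
5. No ring is constructed: all three six-membered rings come from 2-isopropylphenol (1). Order of assembly: ring A (5), first quinone ring (which becomes ring B), then ring C.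

**Route**

Step 1
Reactants: 1 2-isopropylphenol
Product: 3 4,4-dimethoxy-2-isopropylcyclohexa-2,5-dien-1-one, via 2-isopropyl-4-methoxyphenol 2 (not isolated)
Conditions: PhI(OAc)2 (2.2 equiv), MeOH, 0 °C → rt
Reagents that add atoms: methanol CO
Why: Hypervalent-iodine oxidative dearomatisation: PIDA oxidises the phenol twice in MeOH (para-methoxylation to 2, then oxidation of 2) to give the p-quinone monoketal, the electrophilic form of the electron-rich ring.

Step 2
Reactants: 3 4,4-dimethoxy-2-isopropylcyclohexa-2,5-dien-1-one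
Product: 5 4-methoxy-2-isopropyl-5-methylphenol, via 4,4-dimethoxy-2-isopropyl-5-methylcyclohex-2-en-1-one 4 (not isolated)
Conditions: Me2Zn (1.5 equiv), Cu(OTf)2 (5 mol %), P(OEt)3 (10 mol %), PhMe, −30 → 0 °C; aq NH4Cl; then TsOH (10 mol %), CH2Cl2, rt
Reagents that add atoms: dimethylzinc C[Zn]C
Why: Cu-catalysed conjugate addition of a dialkylzinc to a quinone monoketal (phenol umpolung): the monoketal is the reversed-polarity aryl-cation/enolonium equivalent of 2, so the methyl nucleophile adds to the α-unsubstituted enone arm at C5 (next to the ketal carbon), and acid-promoted loss of MeOH rearomatises with OMe ortho to the new methyl; the transient C5 stereocentre of racemic 4 is erased.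

Step 3
Reactants: 5 4-methoxy-2-isopropyl-5-methylphenol
Product: 7 2-bromo-6-isopropyl-3-methyl-1,4-benzoquinone, via 2-bromo-4-methoxy-6-isopropyl-3-methylphenol 6 (not isolated)
Conditions: NBS (1.0 equiv), MeCN, −10 → 0 °C; then CAN (2.3 equiv), H2O, 0 °C
Reagents that add atoms: N-bromosuccinimide O=C1CCC(=O)N1Br; water O
Why: Electrophilic aromatic bromination goes to the only open position ortho to the free OH (the other open carbon is flanked by isopropyl and activated only by OMe), and CAN oxidative demethylation of the p-methoxyphenol in the same MeCN/water medium gives the bromoquinone.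

Step 4
Reactants: 5 4-methoxy-2-isopropyl-5-methylphenol; 7 2-bromo-6-isopropyl-3-methyl-1,4-benzoquinone
Product: 8 2-(4-methoxy-2-isopropyl-5-methylphenoxy)-6-isopropyl-3-methyl-1,4-benzoquinone
Conditions: Cs2CO3 (1.2 equiv), DMF, 0 °C → rt, N2
Reagents that add atoms: none
Why: Addition–elimination on a haloquinone (vinylogous acyl substitution): the phenoxide attacks the bromine-bearing carbon and irreversible loss of bromide fixes the ether next to the ring methyl.

Step 5
Reactants: 8 2-(4-methoxy-2-isopropyl-5-methylphenoxy)-6-isopropyl-3-methyl-1,4-benzoquinone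
Product: 10 4-methoxy-2-(4-methoxy-2-isopropyl-5-methylphenoxy)-6-isopropyl-3-methylphenol, via 2-(4-methoxy-2-isopropyl-5-methylphenoxy)-6-isopropyl-3-methylbenzene-1,4-diol 9 (not isolated)
Conditions: H2 (1 atm), Pd/C, DMF, rt; filter under Ar; then K2CO3 (1.2 equiv), MeI (1.05 equiv), 0 °C → rt
Reagents that add atoms: iodomethane CI
Why: Catalytic hydrogenation of the quinone to the hydroquinone, then Williamson O-methylation with one equivalent of MeI at the OH flanked only by Me and H, because the other OH is buried between the aryloxy and isopropyl groups and hydrogen-bonded to the ether oxygen.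

Step 6
Reactants: 10 4-methoxy-2-(4-methoxy-2-isopropyl-5-methylphenoxy)-6-isopropyl-3-methylphenol; 7 2-bromo-6-isopropyl-3-methyl-1,4-benzoquinone
Product: 11 2-[4-methoxy-2-(4-methoxy-2-isopropyl-5-methylphenoxy)-3-methyl-6-isopropylphenoxy]-3-methyl-6-isopropyl-1,4-benzoquinone
Conditions: 7 (1.5 equiv), Cs2CO3 (1.5 equiv), DMF, rt → 40 °C, N2
Reagents that add atoms: none
Why: The same haloquinone addition–elimination as in step 4, now with the hindered phenoxide of 10; bromide departure drives the reaction and the quinone needs no further oxidation-state change.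

**Compound list**
1 | 2-isopropylphenol | CC(C)c1ccccc1O | starting material
2 | 2-isopropyl-4-methoxyphenol | COc1ccc(O)c(C(C)C)c1 | intermediate
3 | 4,4-dimethoxy-2-isopropylcyclohexa-2,5-dien-1-one | COC1(OC)C=CC(=O)C(C(C)C)=C1 | intermediate
4 | rac-4,4-dimethoxy-2-isopropyl-5-methylcyclohex-2-en-1-one | COC1(OC)C(C)CC(=O)C(C(C)C)=C1 | intermediate
5 | 4-methoxy-2-isopropyl-5-methylphenol | COc1cc(C(C)C)c(O)cc1C | intermediate
6 | 2-bromo-4-methoxy-6-isopropyl-3-methylphenol | COc1cc(C(C)C)c(O)c(Br)c1C | intermediate
7 | 2-bromo-6-isopropyl-3-methyl-1,4-benzoquinone | CC1=C(Br)C(=O)C(C(C)C)=CC1=O | intermediate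
8 | 2-(4-methoxy-2-isopropyl-5-methylphenoxy)-6-isopropyl-3-methyl-1,4-benzoquinone | COc1cc(C(C)C)c(OC2=C(C)C(=O)C=C(C(C)C)C2=O)cc1C | intermediate
9 | 2-(4-methoxy-2-isopropyl-5-methylphenoxy)-6-isopropyl-3-methylbenzene-1,4-diol | COc1cc(C(C)C)c(Oc2c(C)c(O)cc(C(C)C)c2O)cc1C | intermediate
10 | 4-methoxy-2-(4-methoxy-2-isopropyl-5-methylphenoxy)-6-isopropyl-3-methylphenol | COc1cc(C(C)C)c(Oc2c(C)c(OC)cc(C(C)C)c2O)cc1C | intermediate
11 | 2-[4-methoxy-2-(4-methoxy-2-isopropyl-5-methylphenoxy)-3-methyl-6-isopropylphenoxy]-3-methyl-6-isopropyl-1,4-benzoquinone (CNP0335608.0, achiral) | COc1cc(C(C)C)c(Oc2c(C)c(OC)cc(C(C)C)c2OC2=C(C)C(=O)C=C(C(C)C)C2=O)cc1C | target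

**Totals**
Total steps: 6. Longest linear sequence: 6 (1 → 3 → 5 → 7 → 8 → 10 → 11; 5 and 7 are each used twice).

**Three steps most likely to fail, with fallbacks**

Step 2 (methyl addition to the monoketal). Risks are 1,2-addition, electron-transfer reduction back to 2, or sluggish methyl transfer from zinc. The fallback sets out from 3 and returns at 5, replacing the hard methyl metal with a soft sulfur-stabilised one-carbon nucleophile. 2-Lithio-1,3-dithiane (THF/HMPA, −78 °C) adds 1,4 to the unsubstituted enone arm of 3 to give racemic 5-(1,3-dithian-2-yl)-4,4-dimethoxy-2-isopropylcyclohex-2-en-1-one F1. TsOH in CH2Cl2 rearomatises it to 5-(1,3-dithian-2-yl)-4-methoxy-2-isopropylphenol F2. Raney nickel in refluxing EtOH then reduces the dithiane carbon to the methyl group, which gives 5.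

Step 5 (mono-methylation of the hydroquinone). The risk is that MeI does not discriminate well enough between the two OH groups of 9. The fallback sets out from 8 and returns at 10, using a protecting-group differentiation. Reductive acetylation of 8 (Zn, Ac2O, NaOAc) gives 2-(4-methoxy-2-isopropyl-5-methylphenoxy)-6-isopropyl-3-methyl-1,4-phenylene diacetate F3. Mild methanolysis (cat. K2CO3, MeOH, 0 °C) removes only the unhindered acetate to give 4-hydroxy-2-(4-methoxy-2-isopropyl-5-methylphenoxy)-6-isopropyl-3-methylphenyl acetate F4. Methylation (MeI, K2CO3, acetone) gives 4-methoxy-2-(4-methoxy-2-isopropyl-5-methylphenoxy)-6-isopropyl-3-methylphenyl acetate F5. NaOMe in MeOH at 50 °C cleaves the hindered acetate and gives 10.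

Step 6 (second ether bond). The risk is that the di-ortho-substituted phenoxide of 10 is too hindered, or is oxidised by 7 through electron transfer. The fallback sets out from 5 and 10 and returns at 11, bringing in ring C as an aryl-iodine(III) electrophile at the arene oxidation level.
- Methylation of 5 (MeI, K2CO3, acetone) gives 1,4-dimethoxy-2-isopropyl-5-methylbenzene F6.
- F6 (2 equiv) with I2, mCPBA and TsOH·H2O in CH2Cl2/TFE gives bis(2,5-dimethoxy-3-isopropyl-6-methylphenyl)iodonium tosylate F7; iodine enters between OMe and Me, the less hindered open position.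
- The potassium salt of 10 (t-BuOK, THF, rt → 40 °C) is O-arylated by F7 through ligand coupling at iodine, which tolerates ortho substituents on both partners. This gives 2-(2,5-dimethoxy-3-isopropyl-6-methylphenoxy)-5-methoxy-3-(4-methoxy-2-isopropyl-5-methylphenoxy)-1-isopropyl-4-methylbenzene F8.
- CAN (2.2 equiv, MeCN/H2O, 0 °C) oxidatively demethylates the most electron-rich ring, the only one with two para methoxy groups, which gives 11. Selectivity over rings A and B is expected but is the weak point of this fallback.

**Further compounds**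
F1 | step 2 | rac-5-(1,3-dithian-2-yl)-4,4-dimethoxy-2-isopropylcyclohex-2-en-1-one | COC1(OC)C(C2SCCCS2)CC(=O)C(C(C)C)=C1
F2 | step 2 | 5-(1,3-dithian-2-yl)-4-methoxy-2-isopropylphenol | COc1cc(C(C)C)c(O)cc1C1SCCCS1
F3 | step 5 | 2-(4-methoxy-2-isopropyl-5-methylphenoxy)-6-isopropyl-3-methyl-1,4-phenylene diacetate | COc1cc(C(C)C)c(Oc2c(C)c(OC(C)=O)cc(C(C)C)c2OC(C)=O)cc1C
F4 | step 5 | 4-hydroxy-2-(4-methoxy-2-isopropyl-5-methylphenoxy)-6-isopropyl-3-methylphenyl acetate | COc1cc(C(C)C)c(Oc2c(C)c(O)cc(C(C)C)c2OC(C)=O)cc1C
F5 | step 5 | 4-methoxy-2-(4-methoxy-2-isopropyl-5-methylphenoxy)-6-isopropyl-3-methylphenyl acetate | COc1cc(C(C)C)c(Oc2c(C)c(OC)cc(C(C)C)c2OC(C)=O)cc1C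
F6 | step 6 | 1,4-dimethoxy-2-isopropyl-5-methylbenzene | COc1cc(C(C)C)c(OC)cc1C
F7 | step 6 | bis(2,5-dimethoxy-3-isopropyl-6-methylphenyl)iodonium tosylate | COc1cc(C(C)C)c(OC)c([I+]c2c(C)c(OC)cc(C(C)C)c2OC)c1C.Cc1ccc(S(=O)(=O)[O-])cc1
F8 | step 6 | 2-(2,5-dimethoxy-3-isopropyl-6-methylphenoxy)-5-methoxy-3-(4-methoxy-2-isopropyl-5-methylphenoxy)-1-isopropyl-4-methylbenzene | COc1cc(C(C)C)c(Oc2c(C)c(OC)cc(C(C)C)c2Oc2c(C)c(OC)cc(C(C)C)c2OC)cc1C
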